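**Strategy.** Everything rests on building the ε-ring (C1'–C6'), the only carbocycle made in the route (the β-ring is bought as (4R,6R)-actinol), from two acyclic C6 pieces. A Robinson-type annulation of mesityl oxide with ethyl acetoacetate forms C1'–C6' (Michael) and C4'=C5' (aldol condensation) in one operation. It exploits the 1,3-relation of the C3' oxygen to the C5' methyl-bearing alkene carbon and the C1' gem-dimethyl group, and leaves C6', α to the ester and γ to the enone, epimerisable, so that one dynamic ketoreductase step then sets C3' and C6'. Wittig couplings (C15 + C10 + stannyl lactol) build the polyene; a thioester–stannane coupling installs the C8 ketone.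

Key step: step 1

Assumption: (4R,6R)-actinol 27, the C10 dialdehyde 15, phosphonate 9 and (E)-dodec-2-enoic acid 34 are bought; Z isomers from the two Wittig steps are equilibrated thermally to the all-E polyene in step 13.

Step 1
Reactants: 1 mesityl oxide (4-methylpent-3-en-2-one); 2 ethyl acetoacetate
Product: 5 racemic ethyl 2,6,6-trimethyl-4-oxocyclohex-2-ene-1-carboxylate, via Michael adduct 3 (not isolated), via aldol adduct 4 (not isolated)
Conditions: ZnCl2 (cat.), toluene/heptane, reflux, azeotropic removal of water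
Reagents that add atoms: none
Why: The zinc-chelated enol of 2 adds through its central carbon to the β-carbon of 1 (Michael addition, giving the C1'–C6' bond and the quaternary C1' gem-dimethyl centre), the methyl ketone of adduct 3 then enolises toward its CH3 and attacks the chelate-activated acetyl carbonyl (aldol to 4), and loss of water gives the C4'=C5' enone. The closest known reaction type is the Robinson annulation, here in its classical Lewis-acid form for mesityl oxide and an acetoacetate. The ring is closed by a 6-(enolendo)-exo-trig aldol addition followed by dehydration. The one new stereocentre, C6' (ring C1), is formed racemic and needs no control, because it stays epimerisable (α to the ester, γ to the enone) until step 2. The step needs aldol regioselectivity (C4' onto C5', not Claisen attack on the ester or aldol in the opposite sense); the non-basic Lewis-acid conditions secure it, as does the 1,3-dicarbonyl unit, which enolises only between its carbonyls so that its acetyl group can act only as the electrophile. The enone-conjugated alkene position is the thermodynamic one.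

Step 2
Reactants: 5 racemic ethyl 2,6,6-trimethyl-4-oxocyclohex-2-ene-1-carboxylate
Product: 6 ethyl (1R,4R)-4-hydroxy-2,6,6-trimethylcyclohex-2-ene-1-carboxylate
Conditions: ketoreductase (NADPH-dependent, R-selective, from panel screening), NADP+ (cat.), i-PrOH (10% v/v), triethanolamine buffer pH 9, 30 °C
Reagents that add atoms: none
Why: Proposed new method: C1–H of 5 is α to the ester and γ to the enone, so at pH 9 the enantiomers should interconvert through the extended dienolate faster than the slow enantiomer is reduced, while the ketoreductase reduces only the carbonyl and only of the 1R enantiomer, setting C4 (C3') as R by enzyme control and C1 (C6') as R by dynamic kinetic resolution (trans product), after which C1 is no longer vinylogously activated and is fixed; the closest known reaction type is the ketoreductase dynamic reductive kinetic resolution of α-substituted β-keto esters.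

Step 3
Reactants: 6 ethyl (1R,4R)-4-hydroxy-2,6,6-trimethylcyclohex-2-ene-1-carboxylate
Product: 7 ethyl (1R,4R)-4-(tert-butyldimethylsilyloxy)-2,6,6-trimethylcyclohex-2-ene-1-carboxylate
Conditions: TBSCl, imidazole, DMF, rt
Reagents that add atoms: tert-butyldimethylsilyl chloride CC(C)(C)[Si](C)(C)Cl
Why: Standard silylation of the secondary allylic alcohol; the weak base should not epimerise C1.

Step 4
Reactants: 7 ethyl (1R,4R)-4-(tert-butyldimethylsilyloxy)-2,6,6-trimethylcyclohex-2-ene-1-carboxylate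
Product: 8 (1R,4R)-4-(tert-butyldimethylsilyloxy)-2,6,6-trimethylcyclohex-2-ene-1-carbaldehyde
Conditions: i-Bu2AlH (1.05 equiv), CH2Cl2, −78 °C; KNaC4H4O6 (aq.) work-up at 0 °C; used at once
Reagents that add atoms: none
Why: Partial reduction of the hindered ester by i-Bu2AlH at −78 °C should stop at the aluminium hemiacetal, which releases the base-labile aldehyde only on cold work-up.

Step 5
Reactants: 8 (1R,4R)-4-(tert-butyldimethylsilyloxy)-2,6,6-trimethylcyclohex-2-ene-1-carbaldehyde; 9 triethyl (E)-3-methyl-4-phosphonobut-2-enoate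
Product: 11 ethyl (2E,4E)-3-methyl-5-[(1R,4R)-4-(tert-butyldimethylsilyloxy)-2,6,6-trimethylcyclohex-2-en-1-yl]penta-2,4-dienoate, via lithiated phosphonate 10 (not isolated)
Conditions: LiN(SiMe3)2, THF, −78 °C; then 8, −78 to −20 °C
Reagents that add atoms: none
Why: Horner–Wadsworth–Emmons olefination with the stabilised vinylogous phosphonate anion should form C7'=C8' E-selectively and carry over the 9'E alkene of the reagent, the low temperature and weakly basic anion keeping C6' intact.

Step 6
Reactants: 11 ethyl (2E,4E)-3-methyl-5-[(1R,4R)-4-(tert-butyldimethylsilyloxy)-2,6,6-trimethylcyclohex-2-en-1-yl]penta-2,4-dienoate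
Product: 12 (2E,4E)-3-methyl-5-[(1R,4R)-4-(tert-butyldimethylsilyloxy)-2,6,6-trimethylcyclohex-2-en-1-yl]penta-2,4-dien-1-ol
Conditions: i-Bu2AlH (2.2 equiv), CH2Cl2, −78 °C
Reagents that add atoms: none
Why: 1,2-Reduction of the dienoate by i-Bu2AlH gives the allylic alcohol without touching the alkenes or the silyl ether.

Step 7
Reactants: 12 (2E,4E)-3-methyl-5-[(1R,4R)-4-(tert-butyldimethylsilyloxy)-2,6,6-trimethylcyclohex-2-en-1-yl]penta-2,4-dien-1-ol
Product: 14 [(2E,4E)-3-methyl-5-[(1R,4R)-4-(tert-butyldimethylsilyloxy)-2,6,6-trimethylcyclohex-2-en-1-yl]penta-2,4-dienyl]triphenylphosphonium bromide, via allylic bromide 13 (not isolated)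
Conditions: CBr4, PPh3 (2.2 equiv), CH2Cl2, −20 °C to rt
Reagents that add atoms: carbon tetrabromide BrC(Br)(Br)Br; triphenylphosphine c1ccccc1P(c1ccccc1)c1ccccc1
Why: Appel bromination of the primary allylic alcohol under neutral conditions is followed in the same flask by SN2 quaternisation of the bromide with the excess phosphine.

Step 8
Reactants: 14 C15 phosphonium bromide; 15 (2E,4E,6E)-2,7-dimethylocta-2,4,6-trienedial (excess)
Product: 18 (2E,4E,6E,8E,10E,12E)-2,7,11-trimethyl-13-[(1R,4R)-4-(tert-butyldimethylsilyloxy)-2,6,6-trimethylcyclohex-2-en-1-yl]trideca-2,4,6,8,10,12-hexaen-1-ol, via C15 ylide 16 (not isolated), via C25 aldehyde 17 (not isolated)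
Conditions: NaOMe, MeOH/CH2Cl2, 0 °C; then NaBH4, 0 °C
Reagents that add atoms: none
Why: Wittig reaction of the semistabilised ylide with one formyl group of the excess dialdehyde forms C11'=C12', and NaBH4 then reduces the remaining conjugated aldehyde 1,2 to the primary allylic alcohol.

Step 9
Reactants: 18 C25 hexaenol
Product: 20 [(2E,4E,6E,8E,10E,12E)-2,7,11-trimethyl-13-[(1R,4R)-4-(tert-butyldimethylsilyloxy)-2,6,6-trimethylcyclohex-2-en-1-yl]trideca-2,4,6,8,10,12-hexaenyl]triphenylphosphonium bromide, via C25 bromide 19 (not isolated)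
Conditions: CBr4, PPh3 (2.2 equiv), CH2Cl2, −20 °C to rt, dark
Reagents that add atoms: carbon tetrabromide BrC(Br)(Br)Br; triphenylphosphine c1ccccc1P(c1ccccc1)c1ccccc1
Why: Appel bromination and in-flask quaternisation as in step 7, avoiding the protic acid that would endanger the allylic C3' silyl ether.

Step 10
Reactants: 21 tetronic acid (4-hydroxyfuran-2(5H)-one)
Product: 22 4-bromofuran-2(5H)-one
Conditions: (COBr)2, DMF (cat.), CH2Cl2, 0 °C to rt
Reagents that add atoms: oxalyl bromide BrC(=O)C(=O)Br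
Why: Bromo-Vilsmeier activation converts the vinylogous acid hydroxyl into the vinyl bromide by addition–elimination at C4.

Step 11
Reactants: 22 4-bromofuran-2(5H)-one
Product: 23 4-(tributylstannyl)furan-2(5H)-one
Conditions: (Bu3Sn)2, Pd(PPh3)4 (cat., zerovalent palladium), toluene, 90 °C
Reagents that add atoms: hexabutylditin CCCC[Sn](CCCC)(CCCC)[Sn](CCCC)(CCCC)CCCC
Why: Palladium-catalysed stannylation of the electron-poor vinyl bromide (oxidative addition, Sn–Sn transmetalation, reductive elimination) fixes tin at the future C9 without any regiochemical question.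

Step 12
Reactants: 23 4-(tributylstannyl)furan-2(5H)-one
Product: 24 4-(tributylstannyl)-2,5-dihydrofuran-2-ol (racemic lactol)
Conditions: i-Bu2AlH (1.1 equiv), CH2Cl2, −78 °C
Reagents that add atoms: none
Why: i-Bu2AlH at −78 °C reduces the lactone only to the lactol through a stable tetrahedral aluminate and leaves the vinylstannane untouched; the lactol stereocentre is of no consequence.

Step 13
Reactants: 20 C25 phosphonium bromide; 24 4-(tributylstannyl)-2,5-dihydrofuran-2-ol
Product: 26 (2E,4E,6E,8E,10E,12E,14E,16E)-6,11,15-trimethyl-2-(tributylstannyl)-17-[(1R,4R)-4-(tert-butyldimethylsilyloxy)-2,6,6-trimethylcyclohex-2-en-1-yl]heptadeca-2,4,6,8,10,12,14,16-octaen-1-ol, via C25 ylide 25 (not isolated)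
Conditions: NaN(SiMe3)2 (1 equiv on 20, 1 equiv on 24), THF, −78 °C to rt; then heptane, 80 °C, dark
Reagents that add atoms: none
Why: Wittig olefination of the lactol through its open (Z)-hydroxy-enal form makes C11=C12 and releases the C19 hydroxyl, the C9=C10 geometry (C19 cis to C11) being fixed by the former ring, and heating equilibrates the hindered Z isomers to all-E.

Step 14
Reactants: 27 (4R,6R)-4-hydroxy-2,2,6-trimethylcyclohexanone (actinol)
Product: 28 (4R,6R)-4-(tert-butyldimethylsilyloxy)-2,2,6-trimethylcyclohexanone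
Conditions: TBSCl, imidazole, DMF, rt
Reagents that add atoms: tert-butyldimethylsilyl chloride CC(C)(C)[Si](C)(C)Cl
Why: Standard silylation of the secondary alcohol that carries the future C3 stereocentre from the chiral pool.

Step 15
Reactants: 28 (4R,6R)-4-(tert-butyldimethylsilyloxy)-2,2,6-trimethylcyclohexanone; 29 S-ethyl thioacetate
Product: 31 S-ethyl 2-[(4R,6R)-4-(tert-butyldimethylsilyloxy)-1-hydroxy-2,2,6-trimethylcyclohexyl]ethanethioate (C1 epimers), via lithium enolate 30 (not isolated)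
Conditions: LiN(i-Pr)2, THF, −78 °C; then 28, −78 °C; AcOH quench at −78 °C
Reagents that add atoms: none
Why: Aldol addition of the small lithium thioester enolate to the hindered ketone, with a cold acidic quench against retro-aldol; the new carbinol centre is destroyed in step 16.

Step 16
Reactants: 31 S-ethyl 2-[(4R,6R)-4-(tert-butyldimethylsilyloxy)-1-hydroxy-2,2,6-trimethylcyclohexyl]ethanethioate
Product: 32 S-ethyl 2-[(4R)-4-(tert-butyldimethylsilyloxy)-2,6,6-trimethylcyclohex-1-en-1-yl]ethanethioate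
Conditions: SOCl2, pyridine, CH2Cl2, −20 to 0 °C; then DBU (cat.), rt
Reagents that add atoms: none
Why: Dehydration of the tertiary alcohol through its chlorosulfite and base equilibration should funnel both possible alkenes to the endocyclic tetrasubstituted β,γ-unsaturated thioester, because the exocyclic conjugated isomer suffers A(1,3) strain with the flanking methyl groups.

Step 17
Reactants: 26 stannyl octaenol; 32 S-ethyl 2-[(4R)-4-(tert-butyldimethylsilyloxy)-2,6,6-trimethylcyclohex-1-en-1-yl]ethanethioate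
Product: 33 (3R,3'R,6'R)-3,3'-bis(tert-butyldimethylsilyloxy)-19-hydroxy-7,8-dihydro-β,ε-caroten-8-one (all-E)
Conditions: Pd2(dba)3 (cat.), P(2-furyl)3, CuO2PPh2 (copper diphenylphosphinate, monovalent copper, 1.5 equiv), THF, 45 °C, dark
Reagents that add atoms: none
Why: Palladium-catalysed, copper-phosphinate-mediated coupling of a thiol ester with a vinylstannane (Liebeskind–Srogl-type ketone synthesis) runs under neutral conditions with retention of alkene geometry, tolerates the free C19 hydroxyl and forms C8–C9 without exposing the β,γ-unsaturated ketone to base.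

Step 18
Reactants: 33 bis-silylated 19-hydroxy ketone; 34 (E)-dodec-2-enoic acid
Product: 35 (3R,3'R,6'R)-3,3'-bis(tert-butyldimethylsilyloxy)-8-oxo-7,8-dihydro-β,ε-caroten-19-yl (2E)-dodec-2-enoate
Conditions: EDC·HCl, DMAP (cat.), CH2Cl2, 0 °C, dark
Reagents that add atoms: none
Why: Carbodiimide/DMAP esterification of the only free hydroxyl (primary, allylic) at 0 °C, placed late because the resulting α-(acyloxymethyl) enone is base-sensitive.

Step 19
Reactants: 35 bis-silylated ester
Product: 36 (3R,3'R,6'R)-3,3'-dihydroxy-8-oxo-7,8-dihydro-β,ε-caroten-19-yl (2E)-dodec-2-enoate (all-E, target)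
Conditions: HF·pyridine, pyridine, THF, 0 °C to rt, dark
Reagents that add atoms: none
Why: Buffered HF·pyridine cleaves both secondary silyl ethers, the non-basic medium sparing the allylic ester and the weak acidity avoiding ionisation of the allylic C3' alcohol.

**Compound list**

1 | mesityl oxide (4-methylpent-3-en-2-one) | CC(=O)C=C(C)C | starting material
2 | ethyl acetoacetate | CCOC(=O)CC(C)=O | starting material
3 | ethyl 2-acetyl-3,3-dimethyl-5-oxohexanoate (Michael adduct, racemic) | CCOC(=O)C(C(C)=O)C(C)(C)CC(C)=O | intermediate (not isolated)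
4 | ethyl 2-hydroxy-2,6,6-trimethyl-4-oxocyclohexane-1-carboxylate (aldol adduct, racemic) | CCOC(=O)C1C(C)(O)CC(=O)CC1(C)C | intermediate (not isolated)
5 | racemic ethyl 2,6,6-trimethyl-4-oxocyclohex-2-ene-1-carboxylate | CCOC(=O)C1C(C)=CC(=O)CC1(C)C | intermediate
6 | ethyl (1R,4R)-4-hydroxy-2,6,6-trimethylcyclohex-2-ene-1-carboxylate | CCOC(=O)[C@H]1C(C)=C[C@H](O)CC1(C)C | intermediate
7 | ethyl (1R,4R)-4-(tert-butyldimethylsilyloxy)-2,6,6-trimethylcyclohex-2-ene-1-carboxylate | CCOC(=O)[C@H]1C(C)=C[C@H](O[Si](C)(C)C(C)(C)C)CC1(C)C | intermediate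
8 | (1R,4R)-4-(tert-butyldimethylsilyloxy)-2,6,6-trimethylcyclohex-2-ene-1-carbaldehyde | O=C[C@H]1C(C)=C[C@H](O[Si](C)(C)C(C)(C)C)CC1(C)C | intermediate
9 | triethyl (E)-3-methyl-4-phosphonobut-2-enoate | CCOC(=O)/C=C(C)/CP(=O)(OCC)OCC | starting material
10 | lithium salt of 9 (phosphonate carbanion) | [Li+].CCOC(=O)/C=C(C)/[CH-]P(=O)(OCC)OCC | intermediate (not isolated)
11 | ethyl (2E,4E)-3-methyl-5-[(1R,4R)-4-(tert-butyldimethylsilyloxy)-2,6,6-trimethylcyclohex-2-en-1-yl]penta-2,4-dienoate | CCOC(=O)/C=C(C)/C=C/[C@H]1C(C)=C[C@H](O[Si](C)(C)C(C)(C)C)CC1(C)C | intermediate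
12 | (2E,4E)-3-methyl-5-[(1R,4R)-4-(tert-butyldimethylsilyloxy)-2,6,6-trimethylcyclohex-2-en-1-yl]penta-2,4-dien-1-ol | OC/C=C(C)/C=C/[C@H]1C(C)=C[C@H](O[Si](C)(C)C(C)(C)C)CC1(C)C | intermediate
13 | C15 allylic bromide from 12 | BrC/C=C(C)/C=C/[C@H]1C(C)=C[C@H](O[Si](C)(C)C(C)(C)C)CC1(C)C | intermediate (not isolated)
14 | C15 triphenylphosphonium bromide | [Br-].c1ccccc1[P+](c1ccccc1)(c1ccccc1)C/C=C(C)/C=C/[C@H]1C(C)=C[C@H](O[Si](C)(C)C(C)(C)C)CC1(C)C | intermediate
15 | (2E,4E,6E)-2,7-dimethylocta-2,4,6-trienedial | O=C/C(C)=C/C=C/C=C(C)/C=O | starting material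
16 | C15 ylide from 14 | c1ccccc1P(c1ccccc1)(c1ccccc1)=C/C=C(C)/C=C/[C@H]1C(C)=C[C@H](O[Si](C)(C)C(C)(C)C)CC1(C)C | intermediate (not isolated)
17 | C25 aldehyde, (2E,4E,6E,8E,10E,12E)-2,7,11-trimethyl-13-[(1R,4R)-4-(tert-butyldimethylsilyloxy)-2,6,6-trimethylcyclohex-2-en-1-yl]trideca-2,4,6,8,10,12-hexaenal | O=C/C(C)=C/C=C/C=C(C)/C=C/C=C(C)/C=C/[C@H]1C(C)=C[C@H](O[Si](C)(C)C(C)(C)C)CC1(C)C | intermediate (not isolated)
18 | C25 alcohol, the corresponding hexaen-1-ol | OC/C(C)=C/C=C/C=C(C)/C=C/C=C(C)/C=C/[C@H]1C(C)=C[C@H](O[Si](C)(C)C(C)(C)C)CC1(C)C | intermediate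
19 | C25 allylic bromide from 18 | BrC/C(C)=C/C=C/C=C(C)/C=C/C=C(C)/C=C/[C@H]1C(C)=C[C@H](O[Si](C)(C)C(C)(C)C)CC1(C)C | intermediate (not isolated)
20 | C25 triphenylphosphonium bromide | [Br-].c1ccccc1[P+](c1ccccc1)(c1ccccc1)C/C(C)=C/C=C/C=C(C)/C=C/C=C(C)/C=C/[C@H]1C(C)=C[C@H](O[Si](C)(C)C(C)(C)C)CC1(C)C | intermediate
21 | tetronic acid (4-hydroxyfuran-2(5H)-one) | OC1=CC(=O)OC1 | starting material
22 | 4-bromofuran-2(5H)-one | BrC1=CC(=O)OC1 | intermediate
23 | 4-(tributylstannyl)furan-2(5H)-one | CCCC[Sn](CCCC)(CCCC)C1=CC(=O)OC1 | intermediate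
24 | 4-(tributylstannyl)-2,5-dihydrofuran-2-ol (racemic) | CCCC[Sn](CCCC)(CCCC)C1=CC(O)OC1 | intermediate
25 | C25 ylide from 20 | c1ccccc1P(c1ccccc1)(c1ccccc1)=C/C(C)=C/C=C/C=C(C)/C=C/C=C(C)/C=C/[C@H]1C(C)=C[C@H](O[Si](C)(C)C(C)(C)C)CC1(C)C | intermediate (not isolated)
26 | stannyl octaenol (C9 tin, free C19 hydroxyl; name as in step 13) | OC\C(=C/C=C/C(C)=C/C=C/C=C(C)/C=C/C=C(C)/C=C/[C@H]1C(C)=C[C@H](O[Si](C)(C)C(C)(C)C)CC1(C)C)[Sn](CCCC)(CCCC)CCCC | intermediate
27 | (4R,6R)-4-hydroxy-2,2,6-trimethylcyclohexanone (actinol) | O=C1[C@H](C)C[C@@H](O)CC1(C)C | starting material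
28 | (4R,6R)-4-(tert-butyldimethylsilyloxy)-2,2,6-trimethylcyclohexanone | O=C1[C@H](C)C[C@@H](O[Si](C)(C)C(C)(C)C)CC1(C)C | intermediate
29 | S-ethyl thioacetate | CCSC(C)=O | starting material
30 | lithium enolate of 29 | [Li+].[O-]C(=C)SCC | intermediate (not isolated)
31 | S-ethyl 2-[(4R,6R)-4-(tert-butyldimethylsilyloxy)-1-hydroxy-2,2,6-trimethylcyclohexyl]ethanethioate (C1 epimers) | CCSC(=O)CC1(O)[C@H](C)C[C@@H](O[Si](C)(C)C(C)(C)C)CC1(C)C | intermediate
32 | S-ethyl 2-[(4R)-4-(tert-butyldimethylsilyloxy)-2,6,6-trimethylcyclohex-1-en-1-yl]ethanethioate | CCSC(=O)CC1=C(C)C[C@@H](O[Si](C)(C)C(C)(C)C)CC1(C)C | intermediate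
33 | (3R,3'R,6'R)-3,3'-bis(tert-butyldimethylsilyloxy)-19-hydroxy-7,8-dihydro-β,ε-caroten-8-one | OC\C(=C/C=C/C(C)=C/C=C/C=C(C)/C=C/C=C(C)/C=C/[C@H]1C(C)=C[C@H](O[Si](C)(C)C(C)(C)C)CC1(C)C)C(=O)CC1=C(C)C[C@@H](O[Si](C)(C)C(C)(C)C)CC1(C)C | intermediate
34 | (E)-dodec-2-enoic acid | CCCCCCCCC/C=C/C(=O)O | starting material
35 | (3R,3'R,6'R)-3,3'-bis(tert-butyldimethylsilyloxy)-8-oxo-7,8-dihydro-β,ε-caroten-19-yl (2E)-dodec-2-enoate | CCCCCCCCC/C=C/C(=O)OC\C(=C/C=C/C(C)=C/C=C/C=C(C)/C=C/C=C(C)/C=C/[C@H]1C(C)=C[C@H](O[Si](C)(C)C(C)(C)C)CC1(C)C)C(=O)CC1=C(C)C[C@@H](O[Si](C)(C)C(C)(C)C)CC1(C)C | intermediate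
36 | (3R,3'R,6'R)-3,3'-dihydroxy-8-oxo-7,8-dihydro-β,ε-caroten-19-yl (2E)-dodec-2-enoate (all-E) | CCCCCCCCC/C=C/C(=O)OC\C(=C/C=C/C(C)=C/C=C/C=C(C)/C=C/C=C(C)/C=C/[C@H]1C(C)=C[C@H](O)CC1(C)C)C(=O)CC1=C(C)C[C@@H](O)CC1(C)C | target

**Step count and risks**

Total steps: 19. Longest linear sequence: 13 steps (1–9, 13, 17, 18, 19).

Steps most likely to fail:

1. Step 2 (Proposed new method). The racemisation at C1 may be too slow relative to reduction, or the enzyme may discriminate poorly between the two substrate enantiomers, so that cis and trans alcohols form together. Fallback, from 5: catalyst-controlled 1,2-reduction with the Corey–Bakshi–Shibata oxazaborolidine enantiomer that gives 4R (catecholborane, toluene, −78 °C) sets C4 in both C1 epimers. This should give 6 together with the cis epimer ethyl (1S,4R)-4-hydroxy-2,6,6-trimethylcyclohex-2-ene-1-carboxylate F1. The two are separated by chromatography, F1 is epimerised at C1 with NaOEt in EtOH and the equilibrium mixture is recycled, returning to the route at 6.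

2. Step 17. Transmetalation of the α-branched polyenyl stannane may be slow, so that protodestannylation or polyene degradation competes. Fallback, from 26 and 32: thioester 32 is hydrolysed (LiOH, aqueous THF) to 2-[(4R)-4-(tert-butyldimethylsilyloxy)-2,6,6-trimethylcyclohex-1-en-1-yl]acetic acid F2. This is converted with 1-chloro-N,N,2-trimethylprop-1-en-1-amine into the acid chloride 2-[(4R)-4-(tert-butyldimethylsilyloxy)-2,6,6-trimethylcyclohex-1-en-1-yl]acetyl chloride F3. Stannane 26 is first esterified with 34 (EDC·HCl, DMAP) to the stannyl (2E)-dodec-2-enoate F4. A Stille acylation of F4 with F3 (Pd2(dba)3, AsPh3, THF, 50 °C) then forms C8–C9 and returns to the route at 35.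

3. Step 5. The α-centre of aldehyde 8 (C6') may epimerise, or its alkene may migrate into conjugation, under the basic phosphonate conditions. Fallback, from 7: the polarity is reversed so that the ring piece is the nucleophile. LiAlH4 reduction gives [(1R,4R)-4-(tert-butyldimethylsilyloxy)-2,6,6-trimethylcyclohex-2-en-1-yl]methanol F5. Mitsunobu reaction with 1-phenyl-1H-tetrazole-5-thiol gives the sulfide 5-{[(1R,4R)-4-(tert-butyldimethylsilyloxy)-2,6,6-trimethylcyclohex-2-en-1-yl]methylsulfanyl}-1-phenyl-1H-tetrazole F6. Oxidation with H2O2 and (NH4)6Mo7O24 gives the corresponding sulfone F7. Julia–Kocienski olefination of F7 (KN(SiMe3)2, THF, −78 °C) with commercial ethyl (E)-3-methyl-4-oxobut-2-enoate forms C7'=C8' and returns to the route at 11.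

Further compounds
F1 | step 2 | ethyl (1S,4R)-4-hydroxy-2,6,6-trimethylcyclohex-2-ene-1-carboxylate | CCOC(=O)[C@@H]1C(C)=C[C@H](O)CC1(C)C
F2 | step 17 | 2-[(4R)-4-(tert-butyldimethylsilyloxy)-2,6,6-trimethylcyclohex-1-en-1-yl]acetic acid | OC(=O)CC1=C(C)C[C@@H](O[Si](C)(C)C(C)(C)C)CC1(C)C
F3 | step 17 | 2-[(4R)-4-(tert-butyldimethylsilyloxy)-2,6,6-trimethylcyclohex-1-en-1-yl]acetyl chloride | ClC(=O)CC1=C(C)C[C@@H](O[Si](C)(C)C(C)(C)C)CC1(C)C
F4 | step 17 | (2E)-dodec-2-enoate ester of stannyl octaenol 26 | CCCCCCCCC/C=C/C(=O)OC\C(=C/C=C/C(C)=C/C=C/C=C(C)/C=C/C=C(C)/C=C/[C@H]1C(C)=C[C@H](O[Si](C)(C)C(C)(C)C)CC1(C)C)[Sn](CCCC)(CCCC)CCCC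
F5 | step 5 | [(1R,4R)-4-(tert-butyldimethylsilyloxy)-2,6,6-trimethylcyclohex-2-en-1-yl]methanol | OC[C@H]1C(C)=C[C@H](O[Si](C)(C)C(C)(C)C)CC1(C)C
F6 | step 5 | 5-{[(1R,4R)-4-(tert-butyldimethylsilyloxy)-2,6,6-trimethylcyclohex-2-en-1-yl]methylsulfanyl}-1-phenyl-1H-tetrazole | c1ccccc1-n1nnnc1SC[C@H]1C(C)=C[C@H](O[Si](C)(C)C(C)(C)C)CC1(C)C
F7 | step 5 | 5-{[(1R,4R)-4-(tert-butyldimethylsilyloxy)-2,6,6-trimethylcyclohex-2-en-1-yl]methylsulfonyl}-1-phenyl-1H-tetrazole | c1ccccc1-n1nnnc1S(=O)(=O)C[C@H]1C(C)=C[C@H](O[Si](C)(C)C(C)(C)C)CC1(C)C
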